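**Assumption:** Artoindonesianin R (C22H22O7) has no stereocenters, because the prenyl alkene carries two identical methyls. "Single enantiomer" therefore has no content here, and no stereocontrol is needed.

## Retrosynthetic overview
1. Remove the three MOM groups last. The target is 5,7,5′-tri-OH-3-prenyl-2′,4′-dimethoxyflavone.
2. **(Proposed new step)** Form the pyranone ring and the C3–prenyl bond in one Pd(0) step from an o-prenyloxyaryl ynone: ionisation of the aryl–O prenyl bond, 6-endo oxa-Michael, then C-allylation.
3. Make the ynone by adding the lithium acetylide of the B-ring aryl alkyne to the O-prenyl A-ring aldehyde, then oxidising.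
4. The A-ring aldehyde comes from phloroglucinaldehyde (bis-MOM, then O-prenyl). The B-ring alkyne comes from 2,4-dimethoxyphenol (MOM, iodination at C5, Sonogashira).

## Route

**Step 1**
Reactants: 1, 2,4,6-trihydroxybenzaldehyde
Product: 2, 2-hydroxy-4,6-bis(methoxymethoxy)benzaldehyde
Conditions: MOMCl (2.2 equiv), DIPEA, CH2Cl2, 0 °C → rt
Reagents that add atoms: MOMCl, COCCl (adds the two MOM groups)
Why: The 2-OH is hydrogen-bonded to the aldehyde and is much less reactive, so Williamson-type MOM protection occurs at the 4- and 6-OH groups. (Assumed selectivity; it is the standard behaviour of phloroglucinol carbonyl compounds.)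

**Step 2**
Reactants: 2; 3, prenyl bromide (1-bromo-3-methylbut-2-ene)
Product: 4, 2-(3-methylbut-2-enyloxy)-4,6-bis(methoxymethoxy)benzaldehyde
Conditions: 3, K2CO3, DMF, rt, 6 h
Reagents that add atoms: prenyl bromide (reactant 3), CC(C)=CCBr
Why: SN2 O-alkylation of the phenoxide gives the aryl prenyl ether. This is the substrate for the Pd step, and the prenyl group is installed before the ring is formed.

**Step 3**
Reactants: 5, 2,4-dimethoxyphenol
Product: 6, 1-(methoxymethoxy)-2,4-dimethoxybenzene
Conditions: NaH, THF/DMF, 0 °C; then MOMCl, 0 °C → rt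
Reagents that add atoms: MOMCl, COCCl
Why: Standard phenol MOM protection. The 5′-OH is masked as an acetal that is stable to the organolithium and Pd steps and is removed together with the other MOM groups at the end.

**Step 4**
Reactants: 6
Product: 7, 1-iodo-2,4-dimethoxy-5-(methoxymethoxy)benzene
Conditions: NIS (1.05 equiv), MeCN, 0 °C → rt, dark
Reagents that add atoms: NIS, O=C1CCC(=O)N1I (adds I)
Why: Electrophilic aromatic iodination goes to C5 of 6, which is para to one OMe and ortho to another. C3, between two OMe groups, is sterically blocked, and C6 is only meta to both OMe groups. This places the iodide where the flavone C2–aryl bond will sit (1′), with 2′-OMe, 4′-OMe and 5′-OMOM.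

**Step 5**
Reactants: 7; 8, trimethylsilylacetylene
Product: 9, trimethyl[(2,4-dimethoxy-5-(methoxymethoxy)phenyl)ethynyl]silane
Conditions: 8 (1.3 equiv), PdCl2(PPh3)2 (3 mol %), CuI (5 mol %), Et3N/THF, 50 °C
Reagents that add atoms: trimethylsilylacetylene (reactant 8), C[Si](C)(C)C#C
Why: Sonogashira coupling of an electron-rich aryl iodide with a terminal alkyne.

**Step 6**
Reactants: 9
Product: 10, 1-ethynyl-2,4-dimethoxy-5-(methoxymethoxy)benzene
Conditions: K2CO3, MeOH, rt, 1 h
Reagents that add atoms: none
Why: Mild base-mediated C–Si cleavage; the MOM and OMe groups are untouched.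

**Step 7**
Reactants: 10; 4
Product: 11, 1-[2-(prenyloxy)-4,6-bis(MOMO)phenyl]-3-[2,4-dimethoxy-5-(MOMO)phenyl]prop-2-yn-1-ol
Conditions: 10, n-BuLi (1.05 equiv), THF, −78 °C, 30 min; add 4, −78 → 0 °C; sat. NH4Cl quench
Reagents that add atoms: none (n-BuLi only deprotonates; the alkynyl carbon is transferred from 10)
Why: Acetylide 1,2-addition to the aldehyde (Favorskii-type alkynylation). The alkyne C–H (pKa about 25) is deprotonated selectively, and the aryl ethers and MOM groups are inert at −78 °C. The product is a racemic secondary alcohol that is oxidised in the next step.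

**Step 8**
Reactants: 11
Product: 12, 1-[2-(prenyloxy)-4,6-bis(MOMO)phenyl]-3-[2,4-dimethoxy-5-(MOMO)phenyl]prop-2-yn-1-one (ynone)
Conditions: Dess–Martin periodinane (1.5 equiv), NaHCO3, CH2Cl2, 0 °C → rt
Reagents that add atoms: none
Why: Mild, buffered oxidation of a propargylic alcohol to an ynone. The prenyl alkene, the electron-rich arenes and the MOM acetals tolerate it, and the retro-carbonyl stereocenter is destroyed, so nothing is lost.

**Step 9**
Reactants: 12
Product: 13, 5,7-bis(MOMO)-2-[2,4-dimethoxy-5-(MOMO)phenyl]-3-(3-methylbut-2-enyl)-4H-chromen-4-one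
Conditions: Pd2(dba)3 (2.5 mol %), PPh3 (20 mol %), degassed toluene, 90 °C, 12 h, Ar
Reagents that add atoms: none (isomerisation; all atoms of 12 are retained)
Why: Proposed new method: Pd(0) ionises the aryl–O prenyl bond, helped by the o-alkynoyl-substituted phenoxide as leaving group, to give an [η3-prenyl-Pd]+ phenoxide ion pair. The phenoxide then does a 6-endo oxa-Michael addition to the ynone β-carbon (the carbon bearing the B-ring aryl). This gives a chromenolate/allenolate whose central carbon attacks the less-substituted (primary) terminus of the π-allyl in a Tsuji–Trost step. That forms the linear C3–prenyl bond, closes the γ-pyranone and regenerates Pd(0). The closest known reactions are Pd-catalysed cyclisation–allylation of o-alkynylphenols, Au-catalysed carboalkoxylation of o-alkynylaryl allyl ethers, and Tsuji–Trost allylation of soft enolates. Because no proton source is present, protonation to the 3-H flavone cannot compete. The product is achiral.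

**Step 10**
Reactants: 13
Product: 14, Artoindonesianin R
Conditions: 2 M HCl, MeOH/THF (1:1), 50 °C, 3 h
Reagents that add atoms: none (only H is added; CH2O and MeOH leave)
Why: Acid hydrolysis of aryl MOM acetals. The 5-OMOM peri to the carbonyl is cleaved readily and the 5-OH then re-chelates to C4=O. The B-ring methyl ethers, the flavone core and the prenyl alkene survive these mild conditions.

## Consistency check against the target SMILES
- **Ring system and substituents:** 13 is a 2-aryl chromen-4-one with C5, C7 and C5′ oxygenated. The O-prenyl oxygen of the aldehyde becomes O1 and C8a. The C4 and C6 oxygens of the aldehyde become the 7- and 5-oxygens.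
- **Prenyl and B-ring:** The prenyl group ends at C3, bonded to the alkyne carbon that was α to the carbonyl. The B-ring is attached at C2 with 2′-OMe, 4′-OMe and 5′-OH. This matches COc1cc(OC)c(-c2oc3cc(O)cc(O)c3c(=O)c2CC=C(C)C)cc1O.
- **Atom accounting:** 12 and 13 are isomers, C40H50O13 (calculated 12: ynone with three MOM groups). 14 is C22H22O7.
- **Stereochemistry:** There are no stereocenters. The only one formed in the route, the carbinol in 11, is removed in Step 8.

## Compound list
1 | 2,4,6-trihydroxybenzaldehyde | O=Cc1c(O)cc(O)cc1O | starting material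
2 | 2-hydroxy-4,6-bis(methoxymethoxy)benzaldehyde | O=Cc1c(O)cc(OCOC)cc1OCOC | intermediate
3 | prenyl bromide | CC(C)=CCBr | starting material
4 | 2-(prenyloxy)-4,6-bis(methoxymethoxy)benzaldehyde | O=Cc1c(OCC=C(C)C)cc(OCOC)cc1OCOC | intermediate
5 | 2,4-dimethoxyphenol | COc1ccc(O)c(OC)c1 | starting material
6 | 1-(methoxymethoxy)-2,4-dimethoxybenzene | COCOc1ccc(OC)cc1OC | intermediate
7 | 1-iodo-2,4-dimethoxy-5-(methoxymethoxy)benzene | Ic1cc(OCOC)c(OC)cc1OC | intermediate
8 | trimethylsilylacetylene | C[Si](C)(C)C#C | starting material
9 | TMS-alkyne of 7 | C[Si](C)(C)C#Cc1cc(OCOC)c(OC)cc1OC | intermediate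
10 | 1-ethynyl-2,4-dimethoxy-5-(methoxymethoxy)benzene | C#Cc1cc(OCOC)c(OC)cc1OC | intermediate
11 | propargylic alcohol (racemic) | OC(c1c(OCC=C(C)C)cc(OCOC)cc1OCOC)C#Cc1cc(OCOC)c(OC)cc1OC | intermediate
12 | o-prenyloxyaryl ynone | O=C(C#Cc1cc(OCOC)c(OC)cc1OC)c1c(OCC=C(C)C)cc(OCOC)cc1OCOC | intermediate
13 | tri-MOM-protected 3-prenylflavone | CC(C)=CCc1c(-c2cc(OCOC)c(OC)cc2OC)oc2cc(OCOC)cc(OCOC)c2c1=O | intermediate
14 | Artoindonesianin R | COc1cc(OC)c(-c2oc3cc(O)cc(O)c3c(=O)c2CC=C(C)C)cc1O | target

## Step count
- Total steps: 10.
- Longest linear sequence: 8 steps (5 → 6 → 7 → 9 → 10 → 11 → 12 → 13 → 14).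

## Three steps most likely to fail
1. **Step 9 (proposed new Pd-catalysed ionisation/oxa-Michael/C-allylation).**
   - Risks: aryl prenyl ether ionisation may be sluggish, Pd-catalysed C-allylation of the electron-rich phloroglucinol-type ring may compete, and branched (reverse-prenyl) product may form.
   - Fallback (known chemistry, different approach): Baker–Venkataraman route.
     - Acylate 2′-hydroxy-4′,6′-bis(MOMO)acetophenone with 2,4-dimethoxy-5-(MOMO)benzoyl chloride.
     - Rearrange with KOtBu or LiHMDS to the 1,3-diketone.
     - C-prenylate with prenyl bromide and K2CO3.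
     - Cyclodehydrate and remove the MOM groups with p-TsOH/MeOH.
2. **Step 1 (selective bis-MOM protection of phloroglucinaldehyde).**
   - Risks: a tris-MOM or mono-MOM mixture.
   - Fallback: formylate 1,3,5-tris(MOMO)benzene (Vilsmeier) and then selectively cleave the ortho-MOM next to the CHO with a chelating Lewis acid (MgBr2·OEt2 or TiCl4). This reaches 2 by a different disconnection.
3. **Step 10 (MOM removal with the prenyl alkene and 5-OH present).**
   - Risks: acid-mediated hydration or cyclisation of the prenyl alkene.
   - Fallback: rerun the route with benzyl protection on all three phenols (BnBr in Steps 1 and 3, and an o-OBn A-ring aldehyde).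
     - Remove the benzyl groups at the end with BCl3/pentamethylbenzene at −78 °C, which is non-hydrogenolytic and non-acidic towards the alkene.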